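The pitfall in Saturday's and Tuesday's runs is to expect left-handed product to follow the free catalyst: that charge rises by a factor of 2.23, but left-handed product at 10.0 d rises by a factor of 1.33, from 24 % to 32 %. In these flasks, solid reagent dissolves to partner, and partner with free catalyst turns each substrate into its product, while the racemization catalyst interconverts the substrates.

| flask | left-handed substrate | right-handed substrate | solid reagent | free catalyst | racemization catalyst | remark | time |
|---|---|---|---|---|---|---|---|
| Saturday's | 0.33 M | 0.33 M | 0.99 M | 0.22 mM | 0.33 mM | run made earlier |  |
| Tuesday's | 0.33 M | 0.33 M | 0.99 M | 0.49 mM | 0.33 mM | run made earlier |  |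
| flask | 0.33 M | 0.33 M | 0.990 M | 0.33 mM | 0.33 mM |  | 10 d |

| run | time / d | left-handed product / % | left-handed substrate / % |
|---|---|---|---|
| Saturday's | 0.833 | 0 | 49 |
| Saturday's | 1.67 | 2 | 46 |
| Saturday's | 4.00 | 8 | 43 |
| Saturday's | 10.0 | 24 | 33 |
| Tuesday's | 0.833 | 3 | 48 |
| Tuesday's | 1.67 | 4 | 49 |
| Tuesday's | 4.00 | 12 | 43 |
| Tuesday's | 10.0 | 32 | 28 |

(standard deviation of a reading: 1.5 percentage points)

- free catalyst is single-handed; left-handed substrate and right-handed substrate are mirror images of each other, charged as a racemate, each of them at the stated concentration
- solid, in amounts per volume of the solution: solid reagent
- candidate steps: partner + free catalyst + left-handed substrate -> free catalyst + left-handed product; partner + free catalyst + right-handed substrate -> free catalyst + right-handed product; left-handed substrate + racemization catalyst <-> right-handed substrate + racemization catalyst; solid reagent <-> partner; partner + racemization catalyst -> spent catalyst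
- at the start none of the solid reagent is in solution

- left-handed product at 10 d, in percent of the left-handed substrate and right-handed substrate together charged
- the change that raises the amount of left-handed product at 10 d, in percent of the left-handed substrate and right-handed substrate together charged most ("none" if none brings more than 2 percentage points) (maple / oak / alder / none)
- amount of left-handed product at 10 d, in percent of the left-handed substrate and right-handed substrate together charged, after oak

The logarithm of the product ratio divided by that of the catalyst ratio gives 0.359, the apparent catalyst order n, a reading from two points, each good to 1.5 percentage points. On this scale zero is a yield blind to free catalyst and one is a yield proportional to it. Because n lies nearer zero than one, the change to look to is in the supply of partner, oak or alder, and not maple. Scaled from Saturday's run to the flask's 0.33 mM, n gives this text's own estimate of 27.8 %.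

The forecast gives 27.5 %, picks alder and puts oak at 37 %, on the ground that “dissolution is partly limiting”.

The flask gives 26.5 % at 10 d, and alder is the best change, with gains of 20 points for alder, 14 points for oak and 4 points for maple, while oak reaches 40.5 %. The steps and constants are these:

    partner + free catalyst + left-handed substrate → free catalyst + left-handed product (k = 0.100 /M²/s)
    partner + free catalyst + right-handed substrate → free catalyst + right-handed product (k = 0.0390 /M²/s)
    left-handed substrate + racemization catalyst ⇌ right-handed substrate + racemization catalyst, rate k3*[racemization catalyst]*[left-handed substrate] forward; the back reaction follows from the equilibrium constant (k = 0.0240 /M/s)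
    solid reagent ⇌ partner, rate k4*(cs4 - [partner]) while solid is left; crystals form when [partner] > cs4 (solubility = 0.120 M, k = 3.30 × 10⁻⁶ /s)
    partner + racemization catalyst → spent catalyst (k = 6.40 × 10⁻⁶ /M/s)

At 10.0 d the flask holds 0.0300 M of partner, made 1.05 times as fast as it is used up, each step taken net. Carried from this flask to the neighbour with 8.2 × 10⁻⁵ M of free catalyst, n gives 16.1 % of left-handed product, and that neighbour holds 15.3 %.

(The numbers in the tables are simulated with made-up constants, noise included.)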